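# Proposed synthesis of CNP0168637.1 by an oxidative dearomative (4+3) cycloaddition of phlorbenzophenone

**Atom labels.** C1–C9 follow the bicyclo[3.3.1]nonane numbering of acylphloroglucinols: C1 carries benzoyl, C2/C4/C9 are the carbonyls, C3 is the third quaternary carbon, C5 carries geranyl, C6 is CH2, C7 is CH, C8 is CMe2. C10 is the CH2 on C7, C11 the CH bonded to C3, C12 the second CMe2, and C13–C14 the CH2CH2 that returns to C3.

**Compound numbers.** 1 methyl 3,3-dimethylpent-4-enoate; 2 its ozonide; 3 aldehyde ester; 4 ketophosphonate; 5 enone ester; 6 diene ester; 7 diene aldehyde; 8 2,4,6-trihydroxybenzophenone; 9 ortho-quinone methide; 10 C-alkylated arene; 11 oxyallyl cation; 12 tricyclic (4+3) adduct; 13 C8 cation; 14 cage with H on C5; 15 geranyl bromide; 16 C5-lithio cage; 17 target.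

## The problem

The core of 17 is a cage of four rings built on a cyclohexane-1,3,5-trione (ring A, C1–C2–C3–C4–C5–C9) whose three α-carbons C1, C3 and C5 are all quaternary. C1 and C5 are bridged by C8(Me2)–C7–C6 (ring B, a type A bicyclo[3.3.1]nonane-2,4,9-trione with benzoyl on C1 next to quaternary C8). C7 is tied back to C3 by C10–C11 (seven-membered ring C, a homoadamantane), and a cyclopentane (ring D, C3–C11–C12(Me2)–C13–C14) is fused on the C3–C11 bond.

Ring A is the skeleton of 2,4,6-trihydroxybenzophenone with every nucleophilic ring carbon substituted twice. The unit C3–C4(=O)–C5 is a 2-oxyallyl system whose termini are joined through C11–C10–C7–C6. This is the retron of a (4+3) cycloaddition between a phloroglucinol-derived oxyallyl cation and a 1,3-diene, and it is the feature that makes the key step possible.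

There are five stereocentres (C1 S, C3 S, C5 R, C7 R, C11 R in this numbering). The cage locks C1, C3, C5 and C7 relative to one another, so only the absolute sense of the cage and the configuration of C11 (H-11 anti to C2, ring D trans-fused to ring C) need control.

The hard bonds are C1–C8, between two quaternary carbons, and C3–C11, a bond to a neopentyl methine that no polar alkylation can make. Unsymmetrical 3,5-disubstituted acylphloroglucinols are dearomatised without regiocontrol, so the order in which the ring carbons are substituted matters.

The geranyl group (two trisubstituted alkenes) does not survive acid, electrophilic oxidants or radicals near C5. The non-enolisable β-triketone is open to retro-Claisen cleavage by nucleophiles. Geranyl is therefore best introduced last, under non-nucleophilic conditions.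

## Retrosynthesis

**17 ⇒ 14 + 15.** The C5–geranyl bond is cut. This removes the only acid- and oxidant-sensitive group, so that everything before it may use cations and an electrophilic oxidant. In 14 the bridgehead C5–H is the single proton α to a carbonyl, so site selectivity is not in question. Cutting the benzoyl group instead would leave geranyl in place and would require acylation at the more hindered bridgehead next to C8. The forward reaction is deprotonation by a hindered lithium amide and SN2 alkylation with retention at the cage carbon.

**14 ⇒ 12.** The C1–C8 bond is cut and two hydrogens are moved: 14 is an isomer of alkene 12, in which C7 carries an isopropyl group and a C7=C10 double bond. Forward, protonation at C10, a 1,2-hydride shift from the isopropyl methine and capture of the C8 cation 13 by the enol carbon C1 close ring B. This is the cation–enol bond formation that makes type A cores, done here transannularly. Because C7 is already tied to C3, its substituent must sit axial; a flexible chain would cyclise with that branch equatorial and could never reach C3 afterwards. An isopropyl group is chosen over a pre-oxidised C8 because it keeps the side chain simple and lets the C7 configuration be set convergently.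

**12 ⇒ 10 (through 11).** The C3–C11 and C5–C6 bonds are cut together. The precursor 10 is a flat arene with one achiral side chain; the product has rings C and D, two new quaternary or tertiary ring carbons and three stereocentres. The alternative of making C3–C11 by a radical and C5–C6 by alkylation needs two steps and gives no control of C11. The forward reaction must oxidise the phloroglucinol to the C3–C4–C5 oxyallyl cation 11, deliver the diene to one face, and close the seven-membered rather than a five-membered ring.

**10 ⇒ 7 + 8.** The C3–C14 bond is cut. The two free ring positions of 8 are equivalent, so the only selectivity needed is mono- versus dialkylation. The chain must arrive through a CH2 group; acylation–reduction is excluded by the acid-sensitive diene, which points to reductive alkylation with an aldehyde through ortho-quinone methide 9.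

**7 ⇒ 1 + 4.** The diene is cut at C10=C11 (Horner–Wadsworth–Emmons, E-selective) and at C7=C6 (Wittig methylenation of the enone carbonyl). The quaternary C12 is bought in 1, whose vinyl group is cleaved to aldehyde 3.

## Roads not taken

**Alternative 1:** the most obvious plan cuts C3–C11 and C12–C13 in a biomimetic sense. A type A bicycle A1 with an axial prenyl group on C7 and a prenyl group on C3 would be oxidised with Mn(OAc)3 and Cu(OAc)2. The C3 radical would add 7-exo to the C7 prenyl group, and the tertiary radical would add 5-exo to the C3 prenyl group, giving carbinol A2 after oxygen capture. The extra three carbons would then be excised by alkoxy-radical β-scission. The chosen plan is better because A1 itself needs a long bicyclic synthesis (malonyl dichloride annulation or iterative allylation, two bridgehead substitutions) with the C7 substituent in the less stable axial position. Three carbons are built in only to be cut out, and geranyl is present throughout the radical chemistry.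

**Alternative 2:** cut C1–C8, C5–C6 and the bond from C3 to the carbon on C7 in one alkylative dearomatisation–annulation. Arene A3 and 2-(acetoxymethyl)-3-methylbut-2-enal would give adamantane aldol A4 by a Michael/elimination/Michael/aldol sequence. The chosen plan is better for two reasons. The two alkylated ring carbons of A3 (geranyl against pentenyl) are not distinguished by the annulation, so regioisomers are expected. And A4 has a one-carbon bridge between C7 and C3: a ring expansion and a new bond from C11 to the quaternary C12 would still be needed, several steps on a cage that no longer enolises.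

**Alternative 3:** cut C3–C11, C10–C7 and C1–C8 in a radical cascade from monocycle A5, made by dearomative prenylation of A3. Mn(OAc)3 would generate the C3 radical, which should close 5-exo on the pendant vinyl group, then 7-exo on the C5 prenyl group, with oxidation to the C8 cation and closure on C1. The chosen plan is better because the prenylation of A3 has no regiocontrol between C3 and C5. The C3 radical of A5 would also prefer 5-exo attack on the prenyl or geranyl group on C5 (a bicyclo[3.2.1]octane). A radical on one face cannot tell prenyl from geranyl, and C8 would end exo to the ring and out of reach of C1.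

Key step: step 6

## Route

Remark (assumption): the sense of induction of the chiral aryl-λ3-iodane cannot be assigned in advance. The route is written with the (R,R)-reagent; its mirror image, made from the other lactate, is meant if the opposite face is favoured.

Step 1
Reactants: 1 methyl 3,3-dimethylpent-4-enoate
Product: 3 methyl 3,3-dimethyl-4-oxobutanoate, via ozonide 2 (not isolated)
Conditions: O3, CH2Cl2, −78 °C; then PPh3, −78 → 25 °C
Reagents that add atoms: ozone, [O-][O+]=O
Why: Ozonolysis of a monosubstituted alkene with reductive work-up; the aldehyde formed has no α-hydrogen and cannot enolise.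

Step 2
Reactants: 3 methyl 3,3-dimethyl-4-oxobutanoate; 4 dimethyl (3-methyl-2-oxobutyl)phosphonate
Product: 5 methyl (E)-3,3,7-trimethyl-6-oxooct-4-enoate
Conditions: LiCl, i-Pr2NEt, MeCN, 25 °C
Reagents that add atoms: dimethyl (3-methyl-2-oxobutyl)phosphonate (4), COP(=O)(OC)CC(=O)C(C)C
Why: Horner–Wadsworth–Emmons olefination of a non-enolisable aldehyde with a β-ketophosphonate under mild amine/LiCl conditions should give the (E)-enone; this geometry later places C12 on the outside of the diene.

Step 3
Reactants: 5 methyl (E)-3,3,7-trimethyl-6-oxooct-4-enoate
Product: 6 methyl (E)-3,3,7-trimethyl-6-methylideneoct-4-enoate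
Conditions: Ph3PCH3Br, KOt-Bu, THF, 0 → 25 °C
Reagents that add atoms: methyltriphenylphosphonium bromide, C[P+](c1ccccc1)(c1ccccc1)c1ccccc1.[Br-]
Why: Wittig methylenation turns the enone carbonyl (C7) into the 2-isopropyl-1,3-diene; the unstabilised ylide adds 1,2 and should leave the methyl ester untouched at this temperature.

Step 4
Reactants: 6 methyl (E)-3,3,7-trimethyl-6-methylideneoct-4-enoate
Product: 7 (E)-3,3,7-trimethyl-6-methylideneoct-4-enal
Conditions: i-Bu2AlH, CH2Cl2, −78 °C; aqueous sodium potassium tartrate
Reagents that add atoms: none
Why: Partial reduction of a methyl ester at −78 °C stops at the aluminium hemiacetal, which releases the aldehyde on work-up; the diene is inert to the hydride.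

Step 5
Reactants: 8 2,4,6-trihydroxybenzophenone; 7 (E)-3,3,7-trimethyl-6-methylideneoct-4-enal
Product: 10 phenyl{2,4,6-trihydroxy-3-[(E)-3,3,7-trimethyl-6-methylideneoct-4-en-1-yl]phenyl}methanone, via ortho-quinone methide 9 (not isolated)
Conditions: L-proline (cat.), diethyl 2,6-dimethyl-1,4-dihydropyridine-3,5-dicarboxylate, EtOH–CH2Cl2, 25 °C (8 in excess)
Reagents that add atoms: none
Why: Three-component reductive alkylation: amine-catalysed Knoevenagel-type condensation at a free ring carbon gives ortho-quinone methide 9, whose exocyclic C=C is reduced by hydride transfer from the Hantzsch ester. The two free positions of 8 are equivalent, and an excess of 8 should suppress double alkylation.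

Step 6
Reactants: 10 phenyl{2,4,6-trihydroxy-3-[(E)-3,3,7-trimethyl-6-methylideneoct-4-en-1-yl]phenyl}methanone
Product: 12 tricyclic (4+3) adduct (rings A + C + D; enolised 1-benzoyl triketone; isopropyl on C7; C7=C10 double bond; H on C5; new bonds at C3 and C5 syn; H-11 anti to C2), via oxyallyl cation 11 (not isolated)
Conditions: (R,R)-ArI(OAc)2 (trivalent iodine; Ar = 2,6-bis[(R)-1-(mesitylamino)-1-oxopropan-2-yloxy]phenyl), (CF3)2CHOH–CH2Cl2, −40 °C
Reagents that add atoms: none
Why: Proposed new method: two-electron oxidation of the phloroglucinol by the aryl-λ3-iodane (ligand exchange at a phenolic oxygen, loss of the aryl iodide) leaves C2–C1(COPh)–C9 as a neutral enolised β-triketone and therefore an oxyallyl cation over C3–C4(O)–C5 (11), which is taken by the tethered 1,3-diene in an intramolecular (4+3) cycloaddition; the closest known reaction types are the intramolecular (4+3) cycloaddition of oxyallyl cations from α-halo ketones with dienes on a three-atom tether, the cationic cycloadditions that follow hypervalent-iodine dearomatisation of phenols, and enantioselective ortho-spirocyclisations of phenols with chiral aryl-λ3-iodanes. Ring D closes by 5-exo attack of the diene terminus C11 on C3 (tether C14–C13–C12, helped by the gem-dimethyl group), and ring C closes as the seven-membered ring when the allyl-cation terminus C6 is taken by C5, in concert or in a fast second step. Both new bonds form on the same face of the flat ring, so C3 and C5 are set syn. C11 is set by the (E)-geometry of C10=C11, which puts C12 on the outside of the diene, together with the extended arrangement (C10 and C7 over the ring, away from O4) expected for a strongly electrophilic cyclic oxyallyl cation; this gives the trans-fused C/D system with H-11 anti to C2 as in 17, whereas the compact arrangement would give the C11 epimer. The absolute configuration is decided in the first C–C bond formation, while the chiral iodane is still bound to the phenolic oxygen. The step needs (4+3) rather than (3+2) closure and C- rather than O-capture of the allyl cation: the primary terminus C6 is less hindered than C10, C5 is an unsubstituted and strongly nucleophilic enol carbon, and the benzoylated C1 is too electron-poor to compete. Site selectivity needs no control, because the tether reaches only C3, and the isopropyl group on C7 favours the s-cis diene.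

Step 7
Reactants: 12 tricyclic (4+3) adduct
Product: 14 cage with H on C5 ((1R,3S,5R,7R,11R)-1-benzoyl-8,8,12,12-tetramethyl tetracyclic trione; rings A–D), via tertiary C8 cation 13 (not isolated)
Conditions: TfOH (cat.), (CF3)2CHOH–CH2Cl2, 0 → 25 °C
Reagents that add atoms: none
Why: Acid-mediated transannular hydroalkylation, the cation–enol ring closure of type A acylphloroglucinols: Markovnikov protonation at C10 gives the tertiary C7 cation, a 1,2-hydride shift from the isopropyl methine moves the charge to C8 (13), and the enol carbon C1 closes ring B through a chair. C8 can reach C1 only if H-7 ends exo; cations, alkenes and O-alkylated material with the wrong orientation should re-ionise under the conditions, so the sequence is stereoconvergent at C7 and sets C1.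

Step 8
Reactants: 14 cage with H on C5; 15 geranyl bromide
Product: 17 CNP0168637.1, via bridgehead lithium compound 16 (not isolated)
Conditions: lithium 2,2,6,6-tetramethylpiperidide (from n-BuLi and the amine), THF, −78 °C; then 15, −78 → −20 °C
Reagents that add atoms: geranyl bromide (15), CC(C)=CCC/C(C)=C/CBr
Why: Bridgehead deprotonation and C-allylation of a bicyclo[3.3.1]nonane-2,4,9-trione with a hindered lithium amide, as used for bridgehead prenylation of related cores. C5–H is the only proton α to a carbonyl, the carbanion is held by the cage so geranyl enters with retention, and SN2 attack at the primary carbon keeps the (E)-alkene.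

## Compound list

1 | methyl 3,3-dimethylpent-4-enoate | COC(=O)CC(C)(C)C=C | starting material
2 | methyl 3-methyl-3-(1,2,4-trioxolan-3-yl)butanoate (ozonide) | COC(=O)CC(C)(C)C1OCOO1 | intermediate
3 | methyl 3,3-dimethyl-4-oxobutanoate | COC(=O)CC(C)(C)C=O | intermediate
4 | dimethyl (3-methyl-2-oxobutyl)phosphonate | COP(=O)(OC)CC(=O)C(C)C | starting material
5 | methyl (E)-3,3,7-trimethyl-6-oxooct-4-enoate | COC(=O)CC(C)(C)/C=C/C(=O)C(C)C | intermediate
6 | methyl (E)-3,3,7-trimethyl-6-methylideneoct-4-enoate | COC(=O)CC(C)(C)/C=C/C(=C)C(C)C | intermediate
7 | (E)-3,3,7-trimethyl-6-methylideneoct-4-enal | O=CCC(C)(C)/C=C/C(=C)C(C)C | intermediate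
8 | 2,4,6-trihydroxybenzophenone | O=C(c1ccccc1)c1c(O)cc(O)cc1O | starting material
9 | ortho-quinone methide: 4-benzoyl-3,5-dihydroxy-6-[(E)-3,3,7-trimethyl-6-methylideneoct-4-enylidene]cyclohexa-2,4-dien-1-one (exocyclic geometry not defined) | O=C1C=C(O)C(C(=O)c2ccccc2)=C(O)C1=CCC(C)(C)/C=C/C(=C)C(C)C | intermediate
10 | phenyl{2,4,6-trihydroxy-3-[(E)-3,3,7-trimethyl-6-methylideneoct-4-en-1-yl]phenyl}methanone | O=C(c1ccccc1)c1c(O)cc(O)c(CCC(C)(C)/C=C/C(=C)C(C)C)c1O | intermediate
11 | oxyallyl (phenoxonium) cation of 10, charge over C3–C4(O)–C5 | O=C1C=C(O)C(C(=O)c2ccccc2)=C(O)[C+]1CCC(C)(C)/C=C/C(=C)C(C)C | intermediate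
12 | tricyclic (4+3) adduct: ring A (enolised 1-benzoyl triketone, H on C5), ring C (C7=C10, isopropyl on C7), ring D; bonds at C3 and C5 syn, H-11 anti to C2 | [C@@H]12CC(C(C)C)=C[C@@H]3C(C)(C)CC[C@]3(C1=O)C(=O)C(C(=O)c1ccccc1)=C2O | intermediate
13 | tertiary C8 cation (propan-2-ylium on C7, H-7 exo) | [C@@H]12C[C@H]([C+](C)C)C[C@@H]3C(C)(C)CC[C@]3(C1=O)C(=O)C(C(=O)c1ccccc1)=C2O | intermediate
14 | cage with H on C5: (1R,3S,5R,7R,11R)-1-benzoyl-8,8,12,12-tetramethyl tetracyclic 2,4,9-trione (rings A–D) | [C@@H]12C[C@H]3C[C@@H]4C(C)(C)CC[C@]4(C1=O)C(=O)[C@@](C(=O)c1ccccc1)(C2=O)C3(C)C | intermediate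
15 | geranyl bromide, (E)-1-bromo-3,7-dimethylocta-2,6-diene | CC(C)=CCC/C(C)=C/CBr | starting material
16 | C5-lithio derivative of 14 | [Li][C@@]12C[C@H]3C[C@@H]4C(C)(C)CC[C@]4(C1=O)C(=O)[C@@](C(=O)c1ccccc1)(C2=O)C3(C)C | intermediate
17 | CNP0168637.1: (1S,3S,5R,7R,11R)-1-benzoyl-5-[(E)-3,7-dimethylocta-2,6-dienyl]-8,8,12,12-tetramethyl tetracyclic 2,4,9-trione | CC(C)=CCC/C(C)=C/C[C@@]12C[C@H]3C[C@@H]4C(C)(C)CC[C@]4(C1=O)C(=O)[C@@](C(=O)c1ccccc1)(C2=O)C3(C)C | target

## Step count and least certain steps

Total: 8 steps. Longest linear sequence: 8 steps (1 → 17).

**Step 6 (key step, proposed new method).** Four things are most likely to go wrong: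
- capture of the allyl cation through oxygen, or at C10 in a (3+2) sense, in place of seven-membered ring closure;
- reaction through the compact arrangement, which gives the C11 epimer;
- weak facial discrimination by the chiral iodane;
- further oxidation of the enolised product by excess reagent.

The fallback generates the same cation by the classical α-halo ketone route and settles the absolute configuration by separation. It sets out from 10. Double chlorination with N-chlorosuccinimide (first at the free position C5, then ipso at C3) would give the dearomatised dichloride F1. Ionisation of the tertiary C3 chloride with AgBF4 in (CF3)2CHOH and intramolecular (4+3) cycloaddition across the three-atom tether would give the racemic 5-chloro tricycle F2. The acid of step 7 would give the 5-chloro cage F3. Reductive dechlorination with zinc in acetic acid, then separation of the enantiomers on a chiral stationary phase, brings it back to the route at 14.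

**Step 8.** Bridgehead deprotonation may be slow or incomplete in the rigid all-ketone cage, or the amide may attack a carbonyl or transfer an electron to the benzoyl group. The fallback replaces deprotonation by a carbon–halogen handle and sets out from 10. Bromination at C5 with N-bromosuccinimide would give bromo arene F4. Steps 6 and 7 unchanged (the C5 terminus of the oxyallyl cation now carries bromine) would give bromo tricycle F5 and bromo cage F6. Insertion of zinc dust into the bridgehead C–Br bond (a Reformatsky-type reagent) and Pd(PPh3)4-catalysed allylation with 15 at the primary terminus brings it back at 17.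

**Step 7.** The first-formed C7 cation may close on C1 to a five-membered ring before the hydride shift, or the C8 cation may be captured by the enol oxygen and not re-ionise. The fallback splits the cascade and sets out from 12. A weak acid (camphorsulfonic acid, CH2Cl2) would give the cyclic enol ether F7 by O-capture at C8. A separate Lewis-acid step (BF3·OEt2) would then effect the 1,3 O-to-C shift through the ion pair at C8, which avoids the C7 cation. It comes back at 14.

**Step 5.** The ortho-quinone methide may be captured by a second molecule of 8, or a second alkylation may occur, before hydride transfer. The fallback traps the quinone methide with a thiol and reduces in a separate step. It sets out from 8 and 7: three-component condensation with thiophenol would give benzylic sulfide F8, and radical desulfurisation with Bu3SnH and azobisisobutyronitrile brings it back at 10.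

## Further compounds

F1 | step 6 | 4-benzoyl-2,6-dichloro-3,5-dihydroxy-6-[(E)-3,3,7-trimethyl-6-methylideneoct-4-en-1-yl]cyclohexa-2,4-dien-1-one (racemic) | O=C1C(Cl)=C(O)C(C(=O)c2ccccc2)=C(O)C1(Cl)CCC(C)(C)/C=C/C(=C)C(C)C
F2 | step 6 | 5-chloro analogue of 12 (racemic; one enantiomer drawn) | Cl[C@@]12CC(C(C)C)=C[C@@H]3C(C)(C)CC[C@]3(C1=O)C(=O)C(C(=O)c1ccccc1)=C2O
F3 | step 6 | 5-chloro analogue of 14 (racemic; one enantiomer drawn) | Cl[C@@]12C[C@H]3C[C@@H]4C(C)(C)CC[C@]4(C1=O)C(=O)[C@@](C(=O)c1ccccc1)(C2=O)C3(C)C
F4 | step 8 | {3-bromo-2,4,6-trihydroxy-5-[(E)-3,3,7-trimethyl-6-methylideneoct-4-en-1-yl]phenyl}(phenyl)methanone | O=C(c1ccccc1)c1c(O)c(Br)c(O)c(CCC(C)(C)/C=C/C(=C)C(C)C)c1O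
F5 | step 8 | 5-bromo analogue of 12 | Br[C@@]12CC(C(C)C)=C[C@@H]3C(C)(C)CC[C@]3(C1=O)C(=O)C(C(=O)c1ccccc1)=C2O
F6 | step 8 | 5-bromo analogue of 14 | Br[C@@]12C[C@H]3C[C@@H]4C(C)(C)CC[C@]4(C1=O)C(=O)[C@@](C(=O)c1ccccc1)(C2=O)C3(C)C
F7 | step 7 | cyclic enol ether (O on C9 bonded to C8; isomer of 14) | [C@@H]12C[C@H]3C[C@@H]4C(C)(C)CC[C@]4(C1=O)C(=O)C(C(=O)c1ccccc1)=C2OC3(C)C
F8 | step 5 | phenyl{2,4,6-trihydroxy-3-[(E)-3,3,7-trimethyl-6-methylidene-1-(phenylsulfanyl)oct-4-en-1-yl]phenyl}methanone (racemic) | O=C(c1ccccc1)c1c(O)cc(O)c(C(Sc2ccccc2)CC(C)(C)/C=C/C(=C)C(C)C)c1O
A1 | alternative 1 | 1-benzoyl-5-geranyl-4-hydroxy-8,8-dimethyl-3,7-bis(3-methylbut-2-enyl)bicyclo[3.3.1]non-3-ene-2,9-dione with axial prenyl on C7 | CC(C)=CCC/C(C)=C/C[C@@]12C[C@@H](CC=C(C)C)C(C)(C)[C@](C(=O)c3ccccc3)(C2=O)C(=O)C(CC=C(C)C)=C1O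
A2 | alternative 1 | 13-(2-hydroxypropan-2-yl) homologue of 17 (C13 not defined) | CC(C)=CCC/C(C)=C/C[C@@]12C[C@H]3C[C@@H]4C(C)(C)C(C(C)(C)O)C[C@]4(C1=O)C(=O)[C@@](C(=O)c1ccccc1)(C2=O)C3(C)C
A3 | alternative 2 | {3-[(E)-3,7-dimethylocta-2,6-dienyl]-5-(3,3-dimethylpent-4-enyl)-2,4,6-trihydroxyphenyl}(phenyl)methanone | O=C(c1ccccc1)c1c(O)c(C/C=C(\C)CCC=C(C)C)c(O)c(CCC(C)(C)C=C)c1O
A4 | alternative 2 | adamantane aldol: 1-benzoyl-5-geranyl-8,8-dimethyl-3-(3,3-dimethylpent-4-enyl) trione with CH(OH) bridging C7 and C3 (carbinol not defined) | CC(C)=CCC/C(C)=C/C[C@@]12C[C@H]3C(O)[C@@](CCC(C)(C)C=C)(C1=O)C(=O)[C@@](C(=O)c1ccccc1)(C2=O)C3(C)C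
A5 | alternative 3 | 2-benzoyl-4-geranyl-3,5-dihydroxy-4-(3-methylbut-2-enyl)-6-(3,3-dimethylpent-4-enyl)cyclohexa-2,5-dien-1-one | O=C(c1ccccc1)C1=C(O)C(CCC(C)(C)C=C)=C(O)[C@](CC=C(C)C)(C/C=C(\C)CCC=C(C)C)C1=O
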